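No rate constant stands among the given numbers, so the constant wanted for a warm flask has to be read from the two earlier runs.

| flask | substrate | solid reagent | temperature | remark | time |
|---|---|---|---|---|---|
| birch | 10 mM | 5 mM | −45 °C | run made earlier |  |
| ash | 10 mM | 7.5 mM | −20 °C | run made earlier |  |
| dusk | 10 mM | 10.0 mM |  | at 0 °C until 4.0 h, from then on at −40 °C | 6.0 h |
| noon | 10 mM | 10.0 mM | −40 °C |  | 6.0 h |
| midnight | 10 mM | 10.0 mM | 0 °C |  | 6.0 h |
| spring | 10 mM | 10.0 mM | −20 °C |  | 6.0 h |

- birch (time / h: target / %, substrate / %): 0.417: 0.8, 99.9; 0.833: 0.7, 100.1; 2.00: 2.5, 96.3; 5.00: 9.8, 89.9
- ash (time / min: target / %, substrate / %): 10.0: 0, 97.3; 20.0: 1.5, 95.2; 40.0: 3.6, 89.8; 120: 18.1, 62.0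

(each reading ± 0.5 percentage points)

1. the flask that comes out highest in amount of target, in percent of the substrate charged, or "all alike" when all lie within 1.5 percentage points (dusk / noon / midnight / spring / all alike)
2. target at the end, in percent of the substrate charged, dusk
3. target at the end, in percent of the substrate charged, noon
4. target at the end, in percent of the substrate charged, midnight
5. target at the end, in percent of the substrate charged, spring

- as a solid, counted per litre of solution: solid reagent
- at the start none of the solid reagent is in solution

In the ash run at 120 min, the substrate lost exceeds the target gained. The missing 20 percentage points is taken here as a first-order loss, which over the mean substrate of that run comes to 0.123 h⁻¹. The bench rule that a rate doubles every 10 K divides this by 5.66 on the way down to the birch run at −45 °C, and so predicts 10.9% missing by 5.00 h. The birch run shows 0.3 points. Even a ceiling of 2 points, 4 times the scatter of one reading, lies 5.43-fold under the prediction, so the rule stops working here, and with the birch loss taken at that ceiling the loss climbs 3.93-fold per 10 K.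

Carried up to 0 °C, this gives the hot lifetime, the first-order time in which the loss by itself cuts the substrate by a factor 2.72: 0.526 h. The change in dusk comes after 7.61 lifetimes, when 0.0497% of the substrate remains by this reckoning, so dusk should end near midnight in target, and the substrate is worth watching early in the warm stretch. At −20 °C the lifetime is 8.13 h, longer than the run, so the loss by itself leaves spring 47.8% of its substrate at 6.0 h. Target is taken to grow early as the square of time, and that growth reads 2.66-fold per 10 K between the last readings of the two runs, whose charges of solid reagent differ. Set against a substrate dying with the hot lifetime, it gives midnight about 17.7%.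

The forecast says “the substrate is consumed quickly but selectivity is poor” and gives midnight 26%, dusk 25%, noon 22% and spring 50%, with spring highest. Its midnight value stands above this reckoning.

The flasks give dusk 12.7%, midnight 12.7%, noon 22.8% and spring 45.6%, so spring is highest, and midnight falls below both estimates.

    substrate → side product (k = 0.00200 min⁻¹, Ea = 78.0 kJ mol⁻¹)
    2 coupling partner → self-condensation product (k = 1.10 M⁻¹ min⁻¹, Ea = 48.0 kJ mol⁻¹)
    substrate + coupling partner → target (k = 1.30 M⁻¹ min⁻¹, Ea = 48.0 kJ mol⁻¹)
    solid reagent ⇌ coupling partner, rate k4*(cs4 - [coupling partner]) while solid is left; crystals form when [coupling partner] > cs4 (solubility = 9.10 mM, k = 0.00530 min⁻¹)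
    (constants at −20 °C)

Dusk holds 0.00636% of its substrate at 4.00 h, below the 0.0497% reckoned from the lifetime 0.526 h, and its target reads 12.7% then and 12.7% at 6.00 h. The lifetime holds no charge, so for a neighbour of dusk with 40 mM of substrate, 0.250 equiv of solid reagent, the reckoning again puts 0.0497% at the change. That neighbour ends with 0.0090% of its substrate, 92.3% as side product and target at 7.65%.

The readings are calculated with constants of no real substance, and the scatter is random.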